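**Strategy.** The trisubstituted C2=C3 double bond of the 2,6,6-trimethylcyclohex-2-enyl ring is made last among the skeletal bonds, by ring-closing metathesis of an acyclic triene, so that its position cannot drift. The step exploits the 1,7-relationship of two terminal olefins across the gem-dimethyl carbon C6: the isopropenyl group of (S)-limonene becomes C2 with its methyl, limonene C4 is the C1 stereocentre, and a butenyl arm delivers C3. The precursor is a ring-opened, re-branched limonene that already carries the E-configured side chain and a tetramethoxyarene as the masked hydroxy-methoxy-quinone; one operation closes the carbocycle beside an existing stereocentre without touching it.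

Key step: step 10

Remark: the C1 ring stereocentre is never touched after limonene; its descriptor reads R in compounds 13 to 16 only because the CIP ranking of its neighbours changes.

Step 1
Reactants: 1 (S)-limonene
Product: 3 (5S)-7,7-dimethoxy-5-(prop-1-en-2-yl)heptan-2-one, via keto aldehyde 2 (not isolated)
Conditions: O3 (1.0 equiv), CH2Cl2/MeOH, −78 °C; Me2S, −78 °C → rt; then TsOH (cat.), MeOH, rt
Reagents that add atoms: ozone ([O-][O+]=O); methanol (CO)
Why: Chemoselective ozonolysis, in which electrophilic ozone should attack the trisubstituted ring olefin faster than the 1,1-disubstituted isopropenyl group, followed by reductive work-up and acid-catalysed acetalisation that masks only the aldehyde; the stereocentre is not involved.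

Step 2
Reactants: 3 (5S)-7,7-dimethoxy-5-(prop-1-en-2-yl)heptan-2-one
Product: 5 (5S)-7,7-dimethoxy-5-(prop-1-en-2-yl)hept-1-yne, via enol phosphate 4 (not isolated)
Conditions: LDA (1.05 equiv), THF, −78 °C; ClP(O)(OEt)2, −78 °C → rt; then LDA (2.3 equiv), −78 °C → rt
Reagents that add atoms: none
Why: Negishi conversion of a methyl ketone into a terminal alkyne, by kinetic deprotonation at the methyl group, O-phosphorylation and base-induced elimination of the enol phosphate, none of which touches the remote stereocentre or the acetal.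

Step 3
Reactants: 6 1,2,4,5-tetramethoxybenzene
Product: 8 (2,3,5,6-tetramethoxyphenyl)methanol, via aryllithium 7 (not isolated)
Conditions: n-BuLi, TMEDA, THF, 0 °C; (CH2O)n, 0 °C → rt
Reagents that add atoms: formaldehyde from paraformaldehyde (C=O)
Why: Directed ortho-metalation at the position flanked by two methoxy groups, followed by hydroxymethylation of the aryllithium with formaldehyde.

Step 4
Reactants: 8 (2,3,5,6-tetramethoxyphenyl)methanol
Product: 9 3-(chloromethyl)-1,2,4,5-tetramethoxybenzene
Conditions: SOCl2, CH2Cl2, 0 °C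
Reagents that add atoms: thionyl chloride (ClS(Cl)=O)
Why: Chlorodehydroxylation of an electron-rich benzylic alcohol through its chlorosulfite, which should be fast because the benzylic position is activated by the ortho methoxy groups.

Step 5
Reactants: 5 (5S)-7,7-dimethoxy-5-(prop-1-en-2-yl)hept-1-yne; 9 3-(chloromethyl)-1,2,4,5-tetramethoxybenzene
Product: 12 (3S,6E)-6-methyl-3-(prop-1-en-2-yl)-8-(2,3,5,6-tetramethoxyphenyl)oct-6-enal, via alkenylalane 10 (not isolated), via dimethyl acetal 11 (not isolated)
Conditions: Me3Al (2 equiv), Cp2ZrCl2 (0.2 equiv), CH2Cl2, 0 °C → rt; then 9, Pd(PPh3)4 (5 mol %), THF, rt; then 1 M HCl, THF, rt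
Reagents that add atoms: trimethylaluminium (C[Al](C)C); water (O)
Why: Negishi zirconium-catalysed syn-carboalumination puts methyl on the internal and aluminium on the terminal alkyne carbon, which fixes the E geometry, then palladium-catalysed alkenyl–benzyl cross-coupling proceeds with retention and the dilute acid of the work-up hydrolyses the acetal.

Step 6
Reactants: 12 (3S,6E)-6-methyl-3-(prop-1-en-2-yl)-8-(2,3,5,6-tetramethoxyphenyl)oct-6-enal
Product: 13 (3R,6E)-2,2,6-trimethyl-3-(prop-1-en-2-yl)-8-(2,3,5,6-tetramethoxyphenyl)oct-6-enal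
Conditions: KOtBu (3 equiv), MeI (6 equiv), THF, 0 °C, aldehyde added last
Reagents that add atoms: iodomethane (IC)
Why: Exhaustive α-alkylation of the aldehyde potassium enolate with iodomethane should stop at the quaternary, non-enolisable aldehyde, while the neighbouring stereocentre carries no acidic hydrogen and is retained.

Step 7
Reactants: 13 (3R,6E)-2,2,6-trimethyl-3-(prop-1-en-2-yl)-8-(2,3,5,6-tetramethoxyphenyl)oct-6-enal
Product: 14 (6R,8E)-5,5,9-trimethyl-6-(prop-1-en-2-yl)-11-(2,3,5,6-tetramethoxyphenyl)undeca-1,8-dien-4-ol (both C4 epimers)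
Conditions: allylMgBr, Et2O, −78 → 0 °C
Reagents that add atoms: allylmagnesium bromide (C=CC[Mg]Br)
Why: Grignard 1,2-addition of the small allyl nucleophile to the neopentyl aldehyde; the new carbinol centre forms without control and is removed in step 9.

Step 8
Reactants: 14 (6R,8E)-5,5,9-trimethyl-6-(prop-1-en-2-yl)-11-(2,3,5,6-tetramethoxyphenyl)undeca-1,8-dien-4-ol
Product: 15 O-[(6R,8E)-5,5,9-trimethyl-6-(prop-1-en-2-yl)-11-(2,3,5,6-tetramethoxyphenyl)undeca-1,8-dien-4-yl] S-methyl carbonodithioate
Conditions: NaH, imidazole (cat.), THF, 0 °C; CS2; MeI, rt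
Reagents that add atoms: carbon disulfide (S=C=S); iodomethane (IC)
Why: Xanthate formation from the sodium alkoxide, carbon disulfide and iodomethane prepares the hindered secondary alcohol for radical deoxygenation.

Step 9
Reactants: 15 O-[(6R,8E)-5,5,9-trimethyl-6-(prop-1-en-2-yl)-11-(2,3,5,6-tetramethoxyphenyl)undeca-1,8-dien-4-yl] S-methyl carbonodithioate
Product: 16 3-[(2E,6R)-3,7,7-trimethyl-6-(prop-1-en-2-yl)undeca-2,10-dien-1-yl]-1,2,4,5-tetramethoxybenzene
Conditions: Bu3SnH (2 equiv, 0.3 M), AIBN (cat.), benzene, 80 °C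
Reagents that add atoms: none
Why: Barton–McCombie deoxygenation, in which the stannyl radical adds to the thiocarbonyl and the released secondary radical should be reduced by the concentrated tin hydride faster than it can cyclise or abstract an allylic hydrogen, erasing the carbinol centre.

Step 10
Reactants: 16 3-[(2E,6R)-3,7,7-trimethyl-6-(prop-1-en-2-yl)undeca-2,10-dien-1-yl]-1,2,4,5-tetramethoxybenzene
Product: 17 1,2,4,5-tetramethoxy-3-{(2E)-3-methyl-5-[(1S)-2,6,6-trimethylcyclohex-2-en-1-yl]pent-2-en-1-yl}benzene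
Conditions: second-generation Grubbs catalyst (5 mol %), CH2Cl2 (0.005 M), 40 °C
Reagents that add atoms: none
Why: The ruthenium alkylidene should load onto the monosubstituted butenyl terminus, add intramolecularly to the 1,1-disubstituted isopropenyl olefin to give a ruthenacyclobutane, and cyclorevert to the ring C2=C3 bond with loss of ethene. The closest known reaction type is ring-closing metathesis of a 1,7-diene to a trisubstituted cyclohexene. The six-membered carbocycle closes by this intramolecular [2+2] cycloaddition and cycloreversion across a tether of four sp3 carbons, helped by the gem-dimethyl group at C6 (Thorpe–Ingold effect). No stereocentre is created: C1 comes from limonene C4, carries no acidic hydrogen and is not touched by the catalyst. The step needs chemoselectivity among three olefins and a fixed position for the new double bond: the E-trisubstituted side-chain olefin is too hindered to initiate and could only close an eight-membered ring, and a bond made by metathesis between two defined carbons cannot end up in the tetrasubstituted or exocyclic position, as it could in an acid-mediated cyclisation. High dilution suppresses acyclic cross-metathesis, which is in any case reversible.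

Step 11
Reactants: 17 1,2,4,5-tetramethoxy-3-{(2E)-3-methyl-5-[(1S)-2,6,6-trimethylcyclohex-2-en-1-yl]pent-2-en-1-yl}benzene
Product: 18 2,5-dimethoxy-3-{(2E)-3-methyl-5-[(1S)-2,6,6-trimethylcyclohex-2-en-1-yl]pent-2-en-1-yl}cyclohexa-2,5-diene-1,4-dione
Conditions: (NH4)2Ce(NO3)6 (2.5 equiv), MeCN/H2O, 0 °C
Reagents that add atoms: water (O)
Why: Oxidative demethylation of a para-dimethoxy pair (two one-electron oxidations with capture of water and loss of methanol) should give mainly the 2,5-dimethoxy-para-quinone, because the tetraalkoxyarene is far easier to oxidise than the isolated olefins.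

Step 12
Reactants: 18 2,5-dimethoxy-3-{(2E)-3-methyl-5-[(1S)-2,6,6-trimethylcyclohex-2-en-1-yl]pent-2-en-1-yl}cyclohexa-2,5-diene-1,4-dione
Product: 19 2-hydroxy-5-methoxy-3-{(2E)-3-methyl-5-[(1S)-2,6,6-trimethylcyclohex-2-en-1-yl]pent-2-en-1-yl}cyclohexa-2,5-diene-1,4-dione
Conditions: KOH (2 M aq.), MeOH, rt; then 1 M HCl
Reagents that add atoms: potassium hydroxide ([K+].[OH-])
Why: Saponification of a vinylogous ester by addition–elimination, expected at the methoxy group flanked by the alkyl chain and a carbonyl because that group is twisted out of conjugation and its carbon is more electrophilic, and the vinylogous carboxylate formed should resist a second hydrolysis.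

**Compound list**

1 | (S)-limonene, (4S)-1-methyl-4-(prop-1-en-2-yl)cyclohex-1-ene | CC1=CC[C@H](CC1)C(C)=C | starting material
2 | (3S)-6-oxo-3-(prop-1-en-2-yl)heptanal (not isolated) | CC(=O)CC[C@@H](CC=O)C(C)=C | intermediate
3 | (5S)-7,7-dimethoxy-5-(prop-1-en-2-yl)heptan-2-one | CC(=O)CC[C@@H](CC(OC)OC)C(C)=C | intermediate
4 | diethyl (5S)-7,7-dimethoxy-5-(prop-1-en-2-yl)hept-1-en-2-yl phosphate (not isolated) | C=C(OP(=O)(OCC)OCC)CC[C@@H](CC(OC)OC)C(C)=C | intermediate
5 | (5S)-7,7-dimethoxy-5-(prop-1-en-2-yl)hept-1-yne | C#CCC[C@@H](CC(OC)OC)C(C)=C | intermediate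
6 | 1,2,4,5-tetramethoxybenzene | COc1cc(OC)c(OC)cc1OC | starting material
7 | (2,3,5,6-tetramethoxyphenyl)lithium (not isolated) | COc1cc(OC)c(OC)c([Li])c1OC | intermediate
8 | (2,3,5,6-tetramethoxyphenyl)methanol | COc1cc(OC)c(OC)c(CO)c1OC | intermediate
9 | 3-(chloromethyl)-1,2,4,5-tetramethoxybenzene | COc1cc(OC)c(OC)c(CCl)c1OC | intermediate
10 | dimethyl[(1E,5S)-7,7-dimethoxy-2-methyl-5-(prop-1-en-2-yl)hept-1-en-1-yl]alumane (not isolated) | C[Al](C)/C=C(\C)CC[C@@H](CC(OC)OC)C(C)=C | intermediate
11 | 3-[(2E,6S)-8,8-dimethoxy-3-methyl-6-(prop-1-en-2-yl)oct-2-en-1-yl]-1,2,4,5-tetramethoxybenzene (not isolated) | COc1cc(OC)c(OC)c(C/C=C(\C)CC[C@@H](CC(OC)OC)C(C)=C)c1OC | intermediate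
12 | (3S,6E)-6-methyl-3-(prop-1-en-2-yl)-8-(2,3,5,6-tetramethoxyphenyl)oct-6-enal | COc1cc(OC)c(OC)c(C/C=C(\C)CC[C@@H](CC=O)C(C)=C)c1OC | intermediate
13 | (3R,6E)-2,2,6-trimethyl-3-(prop-1-en-2-yl)-8-(2,3,5,6-tetramethoxyphenyl)oct-6-enal | COc1cc(OC)c(OC)c(C/C=C(\C)CC[C@@H](C(C)(C)C=O)C(C)=C)c1OC | intermediate
14 | (6R,8E)-5,5,9-trimethyl-6-(prop-1-en-2-yl)-11-(2,3,5,6-tetramethoxyphenyl)undeca-1,8-dien-4-ol, both C4 epimers | COc1cc(OC)c(OC)c(C/C=C(\C)CC[C@@H](C(C)(C)C(O)CC=C)C(C)=C)c1OC | intermediate
15 | O-[(6R,8E)-5,5,9-trimethyl-6-(prop-1-en-2-yl)-11-(2,3,5,6-tetramethoxyphenyl)undeca-1,8-dien-4-yl] S-methyl carbonodithioate, both C4 epimers | COc1cc(OC)c(OC)c(C/C=C(\C)CC[C@@H](C(C)(C)C(OC(=S)SC)CC=C)C(C)=C)c1OC | intermediate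
16 | 3-[(2E,6R)-3,7,7-trimethyl-6-(prop-1-en-2-yl)undeca-2,10-dien-1-yl]-1,2,4,5-tetramethoxybenzene | COc1cc(OC)c(OC)c(C/C=C(\C)CC[C@@H](C(C)(C)CCC=C)C(C)=C)c1OC | intermediate
17 | 1,2,4,5-tetramethoxy-3-{(2E)-3-methyl-5-[(1S)-2,6,6-trimethylcyclohex-2-en-1-yl]pent-2-en-1-yl}benzene | COc1cc(OC)c(OC)c(C/C=C(\C)CC[C@@H]2C(C)=CCCC2(C)C)c1OC | intermediate
18 | 2,5-dimethoxy-3-{(2E)-3-methyl-5-[(1S)-2,6,6-trimethylcyclohex-2-en-1-yl]pent-2-en-1-yl}cyclohexa-2,5-diene-1,4-dione | COC1=CC(=O)C(OC)=C(C/C=C(\C)CC[C@@H]2C(C)=CCCC2(C)C)C1=O | intermediate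
19 | 2-hydroxy-5-methoxy-3-{(2E)-3-methyl-5-[(1S)-2,6,6-trimethylcyclohex-2-en-1-yl]pent-2-en-1-yl}cyclohexa-2,5-diene-1,4-dione | COC1=CC(=O)C(O)=C(C/C=C(\C)CC[C@@H]2C(C)=CCCC2(C)C)C1=O | target

**Count.** Total steps: 12. Longest linear sequence: 10 (steps 1, 2 and 5 to 12).

**Steps most likely to fail**

1. Step 5. The Lewis-acidic alane may cleave the dimethyl acetal during carboalumination, or the electron-rich benzylic chloride may homocouple instead of cross-coupling. The fallback sets out from ketone 3 and avoids aluminium. Horner–Wadsworth–Emmons olefination with triethyl phosphonoacetate and NaH should give ethyl (2E,6S)-8,8-dimethoxy-3-methyl-6-(prop-1-en-2-yl)oct-2-enoate F1, from which the minor Z isomer would be removed by chromatography. DIBAL-H reduction should give (2E,6S)-8,8-dimethoxy-3-methyl-6-(prop-1-en-2-yl)oct-2-en-1-ol F2, and CBr4/PPh3 should give (2E,6S)-1-bromo-8,8-dimethoxy-3-methyl-6-(prop-1-en-2-yl)oct-2-ene F3. Alkylation of aryllithium 7 (with CuBr·SMe2) by F3 should give acetal 11, and the acid hydrolysis of step 5 brings the route back at aldehyde 12.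

2. Step 6. O-methylation and aldol self-condensation may compete with the second C-methylation at the congested α-carbon, and the base may move the side-chain olefin into conjugation with the arene. The fallback sets out from aldehyde 12 and uses an aza-enolate. Condensation with cyclohexylamine over MgSO4 should give N-cyclohexyl-(3S,6E)-6-methyl-3-(prop-1-en-2-yl)-8-(2,3,5,6-tetramethoxyphenyl)oct-6-en-1-imine F4. Two cycles of LDA at −78 °C and iodomethane should give N-cyclohexyl-(3R,6E)-2,2,6-trimethyl-3-(prop-1-en-2-yl)-8-(2,3,5,6-tetramethoxyphenyl)oct-6-en-1-imine F5. Hydrolysis with aqueous oxalic acid returns to the route at aldehyde 13.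

3. Step 12. Hydroxide may attack the less hindered methoxy-bearing carbon and give the wrong site selectivity, or hydrolysis may run on to the diol. The fallback sets out from quinone 18 and puts the methyl group on under thermodynamic control. Exhaustive hydrolysis with warm aqueous NaOH in ethanol should give 2,5-dihydroxy-3-{(2E)-3-methyl-5-[(1S)-2,6,6-trimethylcyclohex-2-en-1-yl]pent-2-en-1-yl}cyclohexa-2,5-diene-1,4-dione F6. Acid-catalysed methanolysis (MeOH, cat. H2SO4, rt) should then esterify the less hindered vinylogous acid, the one next to the ring hydrogen, because only that methoxy group can lie in the plane of the quinone; this returns to the route at target 19.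

**Further compounds**

F1 | step 5 | ethyl (2E,6S)-8,8-dimethoxy-3-methyl-6-(prop-1-en-2-yl)oct-2-enoate | CCOC(=O)/C=C(\C)CC[C@@H](CC(OC)OC)C(C)=C
F2 | step 5 | (2E,6S)-8,8-dimethoxy-3-methyl-6-(prop-1-en-2-yl)oct-2-en-1-ol | OC/C=C(\C)CC[C@@H](CC(OC)OC)C(C)=C
F3 | step 5 | (2E,6S)-1-bromo-8,8-dimethoxy-3-methyl-6-(prop-1-en-2-yl)oct-2-ene | BrC/C=C(\C)CC[C@@H](CC(OC)OC)C(C)=C
F4 | step 6 | N-cyclohexyl-(3S,6E)-6-methyl-3-(prop-1-en-2-yl)-8-(2,3,5,6-tetramethoxyphenyl)oct-6-en-1-imine | COc1cc(OC)c(OC)c(C/C=C(\C)CC[C@@H](CC=NC2CCCCC2)C(C)=C)c1OC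
F5 | step 6 | N-cyclohexyl-(3R,6E)-2,2,6-trimethyl-3-(prop-1-en-2-yl)-8-(2,3,5,6-tetramethoxyphenyl)oct-6-en-1-imine | COc1cc(OC)c(OC)c(C/C=C(\C)CC[C@@H](C(C)(C)C=NC2CCCCC2)C(C)=C)c1OC
F6 | step 12 | 2,5-dihydroxy-3-{(2E)-3-methyl-5-[(1S)-2,6,6-trimethylcyclohex-2-en-1-yl]pent-2-en-1-yl}cyclohexa-2,5-diene-1,4-dione | OC1=CC(=O)C(O)=C(C/C=C(\C)CC[C@@H]2C(C)=CCCC2(C)C)C1=O
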